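**Retrosynthetic overview**
- Labels: upper isoflavan = ring A (benzo), ring C (pyran), ring B (aryl); lower isoflavan = ring D (benzo), ring F (pyran), ring E (aryl). No pyran ring is built: rings C and F both come intact from 7-hydroxychroman-4-one.
- End game: target ⇐ hydrogenolysis (four OBn and the ring-F C4–OH) ⇐ cis-chroman-4-ol ⇐ transfer hydrogenation with dynamic kinetic resolution of the ring-F ketone (sets lower C3).
- Ring F is attached last, by Pd α-arylation of the chromanone with a ring-E aryl triflate (that ring-E carbon is meta to both other oxygens, so it must be the electrophile).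
- Upper C4–ring E bond: trans-selective Friedel–Crafts capture of the chroman-4-yl cation from the (3R,4R)-isoflavan-4-ol by a mono-TIPS phloroglucinol ether.
- Key step: upper C3–ring B bond by umpolung. The chromanone enol ether becomes an enolonium (trivalent-iodine enolate) and is attacked by the electron-rich arene; transfer hydrogenation then sets upper C3 and C4.

Assumption: RuCl[(R,R)-TsDPEN](p-cymene) gives the (4R)-carbinol, the sense established for 4-chromanone and 1-tetralone.

**Step 1**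
Reactants: 1 7-hydroxychroman-4-one
Product: 2 7-(benzyloxy)chroman-4-one
Conditions: BnBr, K2CO3, DMF, rt
Reagents that add atoms: benzyl bromide, BrCc1ccccc1
Why: Williamson ether synthesis on the phenoxide; the benzyl ether survives every later step until the final hydrogenolysis.

**Step 2**
Reactants: 2 7-(benzyloxy)chroman-4-one
Product: 3 {[7-(benzyloxy)-2H-chromen-4-yl]oxy}trimethylsilane
Conditions: TMSOTf, Et3N, CH2Cl2, 0 °C; pentane, filter, concentrate, use crude
Reagents that add atoms: trimethylsilyl trifluoromethanesulfonate, C[Si](C)(C)OS(=O)(=O)C(F)(F)F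
Why: Soft enolisation and O-silylation (silyl enol ether formation); only C3 is enolisable, and the conditions are too mild for retro-oxa-Michael opening of the pyranone.

**Step 3**
Reactants: 4 2,6-dimethoxyphenol
Product: 5 2-(benzyloxy)-1,3-dimethoxybenzene
Conditions: BnBr, K2CO3, DMF, 60 °C
Reagents that add atoms: benzyl bromide, BrCc1ccccc1
Why: Williamson ether synthesis; the free phenol would be oxidised by the iodine reagent of step 4, so it is masked as a hydrogenolysable ether.

**Step 4 (key step)**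
Reactants: 3 {[7-(benzyloxy)-2H-chromen-4-yl]oxy}trimethylsilane; 5 2-(benzyloxy)-1,3-dimethoxybenzene
Product: 7 rac-7-(benzyloxy)-3-[3-(benzyloxy)-2,4-dimethoxyphenyl]chroman-4-one, via enolonium tosylate 6 (not isolated)
Conditions: PhI(OH)OTs (1.2 equiv), BF3·OEt2 (1.5 equiv), CH2Cl2, −78 °C, add 3, 5 min; then 5 (3 equiv), −78 °C to rt
Reagents that add atoms: none
Why: Proposed new method: the O-bound trivalent-iodine enolate (enolonium) formed from the silyl enol ether and BF3-activated PhI(OH)OTs is an α-keto cation equivalent, so the normally nucleophilic C3 is attacked by the normally nucleophilic C4 of arene 5 (ortho and para to the two OMe groups, the twisted central OBn directing only weakly) in an umpolung Friedel–Crafts-type α-arylation with loss of PhI; the closest known reaction is the enolonium α-arylation of ketone silyl enol ethers with indoles and pyrroles, and the new C3 centre is racemic and epimerisable, being set in step 5.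

**Step 5**
Reactants: 7 rac-7-(benzyloxy)-3-[3-(benzyloxy)-2,4-dimethoxyphenyl]chroman-4-one
Product: 8 (3R,4R)-7-(benzyloxy)-3-[3-(benzyloxy)-2,4-dimethoxyphenyl]chroman-4-ol (3,4-cis)
Conditions: RuCl[(R,R)-TsDPEN](p-cymene) (2 mol %), HCO2H/Et3N 5:2, EtOAc, 40 °C
Reagents that add atoms: none
Why: Noyori asymmetric transfer hydrogenation under dynamic kinetic resolution: C3 epimerises through the enol while the (R,R) catalyst reduces the (3R) ketone fastest from the face opposite the aryl group, giving the cis (3R,4R) alcohol.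

**Step 6**
Reactants: 9 5-methoxybenzene-1,3-diol
Product: 10 3-methoxy-5-[tri(propan-2-yl)silyloxy]phenol
Conditions: TIPSCl (1.0 equiv), imidazole, DMF, 0 °C to rt; diol and bis-ether recycled
Reagents that add atoms: chlorotri(propan-2-yl)silane, CC(C)[Si](Cl)(C(C)C)C(C)C
Why: Statistical mono-silylation of a symmetrical diol (the two OH groups are equivalent, so only one mono-ether can form); the bulky TIPS ether later shields its two ortho carbons.

**Step 7**
Reactants: 8 (3R,4R)-7-(benzyloxy)-3-[3-(benzyloxy)-2,4-dimethoxyphenyl]chroman-4-ol; 10 3-methoxy-5-[tri(propan-2-yl)silyloxy]phenol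
Product: 12 2-[(3R,4S)-7-(benzyloxy)-3-[3-(benzyloxy)-2,4-dimethoxyphenyl]chroman-4-yl]-3-methoxy-5-[tri(propan-2-yl)silyloxy]phenol, via chroman-4-ylium cation 11 (not isolated)
Conditions: 10 (4 equiv), BF3·OEt2 (30 mol %), CH2Cl2, −40 to −10 °C, slow addition of 8
Reagents that add atoms: none
Why: Friedel–Crafts alkylation (SN1): BF3 ionises the benzylic alcohol to a cation stabilised by the ring-A oxygens, the excess phloroglucinol-type arene competes with ring A and attacks anti to the C3 aryl group (C4 becomes S, 3,4-trans) at the one carbon that is ortho to its free OH and not next to the TIPS ether, and C3 is untouched.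

**Step 8**
Reactants: 12 (the phenol from step 7)
Product: 13 2-[(3R,4S)-7-(benzyloxy)-3-[3-(benzyloxy)-2,4-dimethoxyphenyl]chroman-4-yl]-3-methoxy-5-[tri(propan-2-yl)silyloxy]phenyl trifluoromethanesulfonate
Conditions: Tf2O, pyridine, CH2Cl2, −20 to 0 °C
Reagents that add atoms: trifluoromethanesulfonic anhydride, FC(F)(F)S(=O)(=O)OS(=O)(=O)C(F)(F)F
Why: O-sulfonylation of the only free phenol, which turns the ring-E carbon meta to the other two oxygens into a cross-coupling electrophile.

**Step 9**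
Reactants: 13 (the aryl triflate from step 8)
Product: 15 5-(benzyloxy)-2-[(3R,4S)-7-(benzyloxy)-3-[3-(benzyloxy)-2,4-dimethoxyphenyl]chroman-4-yl]-3-methoxyphenyl trifluoromethanesulfonate, via caesium phenolate 14 (not isolated)
Conditions: CsF (3 equiv), BnBr (1.5 equiv), DMF, 0 °C to rt
Reagents that add atoms: benzyl bromide, BrCc1ccccc1
Why: Fluoride desilylation followed by in situ Williamson benzylation; the silyl ether has done its directing job and is exchanged for a benzyl ether that leaves in the final hydrogenolysis.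

**Step 10**
Reactants: 15 (the benzyl ether triflate from step 9); 2 7-(benzyloxy)chroman-4-one
Product: 16 7-(benzyloxy)-3-{5-(benzyloxy)-2-[(3R,4S)-7-(benzyloxy)-3-[3-(benzyloxy)-2,4-dimethoxyphenyl]chroman-4-yl]-3-methoxyphenyl}chroman-4-one (both C3 epimers of the new chromanone)
Conditions: 2 (2 equiv), Pd2(dba)3 (2.5 mol %), XPhos (6 mol %), K3PO4 (3 equiv), toluene, 90 °C
Reagents that add atoms: none
Why: Palladium-catalysed ketone α-arylation (Buchwald–Hartwig type): the potassium enolate of 2 couples with the aryl triflate after oxidative addition to zerovalent palladium, forming the ring E–ring F bond; the new α-centre is an epimer mixture because it is set in step 11.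

**Step 11**
Reactants: 16 (the coupled chromanone from step 10)
Product: 17 (3R,4R)-7-(benzyloxy)-3-{5-(benzyloxy)-2-[(3R,4S)-7-(benzyloxy)-3-[3-(benzyloxy)-2,4-dimethoxyphenyl]chroman-4-yl]-3-methoxyphenyl}chroman-4-ol (3,4-cis in ring F)
Conditions: RuCl[(R,R)-TsDPEN](p-cymene) (3 mol %), HCO2H/Et3N 5:2, EtOAc/DMF, 40 °C
Reagents that add atoms: none
Why: Second Noyori transfer hydrogenation under dynamic kinetic resolution: the α-aryl ketone epimerises and the (R,R) catalyst overrides the remote stereocentres to give the cis (3R,4R) alcohol of ring F.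

**Step 12**
Reactants: 17 (the cis alcohol from step 11)
Product: 18 (3R,4S)-4-{4-hydroxy-2-[(3R)-7-hydroxychroman-3-yl]-6-methoxyphenyl}-3-(3-hydroxy-2,4-dimethoxyphenyl)chroman-7-ol (CNP0305801.1)
Conditions: H2 (1 atm), 10 % Pd/C, EtOAc/EtOH 1:1, AcOH (5 equiv), rt
Reagents that add atoms: none
Why: Catalytic hydrogenolysis cleaves the four benzyl ethers and, by direct C–O cleavage, the para-oxygenated benzylic C–OH of ring F, so lower C3 keeps its configuration (descriptor R) and the upper 3R,4S centres are untouched.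

**Compound list**
1 | 7-hydroxychroman-4-one | O=C1CCOc2cc(O)ccc21 | starting material
2 | 7-(benzyloxy)chroman-4-one | O=C1CCOc2cc(OCc3ccccc3)ccc21 | intermediate
3 | {[7-(benzyloxy)-2H-chromen-4-yl]oxy}trimethylsilane | C[Si](C)(C)OC1=CCOc2cc(OCc3ccccc3)ccc21 | intermediate
4 | 2,6-dimethoxyphenol | COc1cccc(OC)c1O | starting material
5 | 2-(benzyloxy)-1,3-dimethoxybenzene | COc1cccc(OC)c1OCc1ccccc1 | intermediate
6 | [7-(benzyloxy)-2H-chromen-4-yl]oxy(phenyl)iodanyl 4-methylbenzenesulfonate (enolonium, not isolated) | Cc1ccc(cc1)S(=O)(=O)OI(c1ccccc1)OC1=CCOc2cc(OCc3ccccc3)ccc21 | intermediate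
7 | rac-7-(benzyloxy)-3-[3-(benzyloxy)-2,4-dimethoxyphenyl]chroman-4-one | O=C1C(c2ccc(OC)c(OCc3ccccc3)c2OC)COc2cc(OCc3ccccc3)ccc21 | intermediate
8 | (3R,4R)-7-(benzyloxy)-3-[3-(benzyloxy)-2,4-dimethoxyphenyl]chroman-4-ol | O[C@@H]1[C@H](c2ccc(OC)c(OCc3ccccc3)c2OC)COc2cc(OCc3ccccc3)ccc21 | intermediate
9 | 5-methoxybenzene-1,3-diol | COc1cc(O)cc(O)c1 | starting material
10 | 3-methoxy-5-[tri(propan-2-yl)silyloxy]phenol | COc1cc(O)cc(O[Si](C(C)C)(C(C)C)C(C)C)c1 | intermediate
11 | (3R)-7-(benzyloxy)-3-[3-(benzyloxy)-2,4-dimethoxyphenyl]chroman-4-ylium (not isolated) | [CH+]1[C@H](c2ccc(OC)c(OCc3ccccc3)c2OC)COc2cc(OCc3ccccc3)ccc21 | intermediate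
12 | 2-[(3R,4S)-7-(benzyloxy)-3-[3-(benzyloxy)-2,4-dimethoxyphenyl]chroman-4-yl]-3-methoxy-5-[tri(propan-2-yl)silyloxy]phenol | COc1cc(O[Si](C(C)C)(C(C)C)C(C)C)cc(O)c1[C@H]1[C@H](c2ccc(OC)c(OCc3ccccc3)c2OC)COc2cc(OCc3ccccc3)ccc21 | intermediate
13 | 2-[(3R,4S)-7-(benzyloxy)-3-[3-(benzyloxy)-2,4-dimethoxyphenyl]chroman-4-yl]-3-methoxy-5-[tri(propan-2-yl)silyloxy]phenyl trifluoromethanesulfonate | COc1cc(O[Si](C(C)C)(C(C)C)C(C)C)cc(OS(=O)(=O)C(F)(F)F)c1[C@H]1[C@H](c2ccc(OC)c(OCc3ccccc3)c2OC)COc2cc(OCc3ccccc3)ccc21 | intermediate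
14 | caesium 4-[(3R,4S)-7-(benzyloxy)-3-[3-(benzyloxy)-2,4-dimethoxyphenyl]chroman-4-yl]-3-methoxy-5-[(trifluoromethanesulfonyl)oxy]phenolate (not isolated) | COc1cc([O-])cc(OS(=O)(=O)C(F)(F)F)c1[C@H]1[C@H](c2ccc(OC)c(OCc3ccccc3)c2OC)COc2cc(OCc3ccccc3)ccc21.[Cs+] | intermediate
15 | 5-(benzyloxy)-2-[(3R,4S)-7-(benzyloxy)-3-[3-(benzyloxy)-2,4-dimethoxyphenyl]chroman-4-yl]-3-methoxyphenyl trifluoromethanesulfonate | COc1cc(OCc2ccccc2)cc(OS(=O)(=O)C(F)(F)F)c1[C@H]1[C@H](c2ccc(OC)c(OCc3ccccc3)c2OC)COc2cc(OCc3ccccc3)ccc21 | intermediate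
16 | 7-(benzyloxy)-3-{5-(benzyloxy)-2-[(3R,4S)-7-(benzyloxy)-3-[3-(benzyloxy)-2,4-dimethoxyphenyl]chroman-4-yl]-3-methoxyphenyl}chroman-4-one (C3 epimers of the chromanone) | O=C1C(c2cc(OCc3ccccc3)cc(OC)c2[C@H]2[C@H](c3ccc(OC)c(OCc4ccccc4)c3OC)COc3cc(OCc4ccccc4)ccc32)COc2cc(OCc3ccccc3)ccc21 | intermediate
17 | (3R,4R)-7-(benzyloxy)-3-{5-(benzyloxy)-2-[(3R,4S)-7-(benzyloxy)-3-[3-(benzyloxy)-2,4-dimethoxyphenyl]chroman-4-yl]-3-methoxyphenyl}chroman-4-ol | O[C@@H]1[C@H](c2cc(OCc3ccccc3)cc(OC)c2[C@H]2[C@H](c3ccc(OC)c(OCc4ccccc4)c3OC)COc3cc(OCc4ccccc4)ccc32)COc2cc(OCc3ccccc3)ccc21 | intermediate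
18 | (3R,4S)-4-{4-hydroxy-2-[(3R)-7-hydroxychroman-3-yl]-6-methoxyphenyl}-3-(3-hydroxy-2,4-dimethoxyphenyl)chroman-7-ol | COc1ccc([C@@H]2COc3cc(O)ccc3[C@H]2c2c(OC)cc(O)cc2[C@@H]2COc3cc(O)ccc3C2)c(OC)c1O | target

**Totals**
Total step count: 12.
Longest linear sequence: 10 steps (1, 2, 4, 5, 7, 8, 9, 10, 11, 12).

**Three steps most likely to fail**

Step 4 (enolonium arylation). The risks are loss of the C2 proton from the enolonium to give the chromone, and oxidation of arene 5 instead of C–C bond formation. The fallback sets out from 5 and returns at 7, moving the umpolung onto the arene. Arene 5 reacts with MesI(OAc)2 and TfOH (CH2Cl2, 0 °C) at the same ring carbon to give [3-(benzyloxy)-2,4-dimethoxyphenyl](2,4,6-trimethylphenyl)iodonium trifluoromethanesulfonate F1. Cu(OTf)2 (10 mol %) in CH2Cl2 at rt then transfers the trioxygenated aryl group of F1 to silyl enol ether 3, the mesityl group staying on iodine, to give 7.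

Step 7 (Friedel–Crafts union). The risks are attack at a ring carbon next to the TIPS ether, and self-alkylation of ring A. The fallback sets out from 8 and 10 and returns at 12, delivering the cation to the phenol through its own oxygen. Mitsunobu etherification of 8 with 10 (PPh3, DIAD, THF, 0 °C, inversion at C4) gives (3R,4S)-7-(benzyloxy)-3-[3-(benzyloxy)-2,4-dimethoxyphenyl]-4-{3-methoxy-5-[tri(propan-2-yl)silyloxy]phenoxy}chroman F2. Bi(OTf)3 (5 mol %) in toluene at −20 °C then induces the O-to-C 1,3-benzyl shift; the contact ion pair collapses at the ortho carbon next to OMe, anti to the C3 aryl group, to give 12.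

Step 10 (α-arylation with a hindered triflate). The risks are slow coupling next to the bulky diarylmethyl group and triflate hydrolysis. The fallback sets out from 10, 2 and 8 and returns at 16, attaching ring F before the Friedel–Crafts step. Triflation of 10 (Tf2O, pyridine) gives the unhindered 3-methoxy-5-[tri(propan-2-yl)silyloxy]phenyl trifluoromethanesulfonate F3. Pd α-arylation of 2 with F3 under the step-10 conditions gives rac-7-(benzyloxy)-3-{3-methoxy-5-[tri(propan-2-yl)silyloxy]phenyl}chroman-4-one F4. BF3·OEt2-catalysed coupling of 8 with F4 (ring D is deactivated by its carbonyl, so ring E reacts) gives 7-(benzyloxy)-3-{2-[(3R,4S)-7-(benzyloxy)-3-[3-(benzyloxy)-2,4-dimethoxyphenyl]chroman-4-yl]-3-methoxy-5-[tri(propan-2-yl)silyloxy]phenyl}chroman-4-one F5. CsF and BnBr as in step 9 convert F5 into 16.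

**Further compounds**
F1 | step 4 | [3-(benzyloxy)-2,4-dimethoxyphenyl](2,4,6-trimethylphenyl)iodonium trifluoromethanesulfonate | COc1ccc([I+]c2c(C)cc(C)cc2C)c(OC)c1OCc1ccccc1.[O-]S(=O)(=O)C(F)(F)F
F2 | step 7 | (3R,4S)-7-(benzyloxy)-3-[3-(benzyloxy)-2,4-dimethoxyphenyl]-4-{3-methoxy-5-[tri(propan-2-yl)silyloxy]phenoxy}chroman | COc1cc(O[C@H]2[C@H](c3ccc(OC)c(OCc4ccccc4)c3OC)COc3cc(OCc4ccccc4)ccc32)cc(O[Si](C(C)C)(C(C)C)C(C)C)c1
F3 | step 10 | 3-methoxy-5-[tri(propan-2-yl)silyloxy]phenyl trifluoromethanesulfonate | COc1cc(OS(=O)(=O)C(F)(F)F)cc(O[Si](C(C)C)(C(C)C)C(C)C)c1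
F4 | step 10 | rac-7-(benzyloxy)-3-{3-methoxy-5-[tri(propan-2-yl)silyloxy]phenyl}chroman-4-one | O=C1C(c2cc(OC)cc(O[Si](C(C)C)(C(C)C)C(C)C)c2)COc2cc(OCc3ccccc3)ccc21
F5 | step 10 | 7-(benzyloxy)-3-{2-[(3R,4S)-7-(benzyloxy)-3-[3-(benzyloxy)-2,4-dimethoxyphenyl]chroman-4-yl]-3-methoxy-5-[tri(propan-2-yl)silyloxy]phenyl}chroman-4-one (C3 epimers of the chromanone) | O=C1C(c2cc(O[Si](C(C)C)(C(C)C)C(C)C)cc(OC)c2[C@H]2[C@H](c3ccc(OC)c(OCc4ccccc4)c3OC)COc3cc(OCc4ccccc4)ccc32)COc2cc(OCc3ccccc3)ccc21
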